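The synthesis rests on disconnecting ring B at C8–C8'. C8 sits next to C7, whose hydroxyl can be carried as an aryl ketone, and the methyl group on C8' can be carried as the carbonyl carbon C9' of an imide; C8 and C8' are then both enolate carbons, and oxidation of the bis-enolate joins them. In one operation this closes the seven-membered ring B (C1, C2, C1', C7', C8', C8, C7), makes its last skeletal bond and sets C8' and C8. The precursor is a ring-B-open keto imide: ring A carries a propanoyl group, the quaternary C1' a 3-oxazolidinonyl-3-oxopropyl chain, and ring C is masked as the 3,5-dimethoxycyclohexa-2,5-diene made by Birch reductive alkylation of a biaryl.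

Key step: step 7

Remark on the chemistry: ring A is the trimethoxyarene (C1–C6), ring B the seven-membered ring, ring C the spiro six-membered ring (C1'–C6'), and C9 and C9' are the carbons on C8 and C8'; it is assumed that the target (7R,8S,8'R), whose C7, C8 and C8' substituents are all pseudo-equatorial on ring B, is the more stable C7 epimer, and step 11 relies on this.

Step 1
Reactants: 1 2-bromo-3,4,5-trimethoxybenzaldehyde; 2 3,5-dimethoxyphenylboronic acid
Product: 3 2-(3,5-dimethoxyphenyl)-3,4,5-trimethoxybenzaldehyde
Conditions: Pd(OAc)2 (2 mol %), SPhos (4 mol %), K3PO4, toluene/H2O, 90 °C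
Reagents that add atoms: none
Why: Suzuki–Miyaura coupling, in which the bulky electron-rich biaryl phosphine lets zerovalent palladium insert into the doubly ortho-substituted C–Br bond while the unhindered boronic acid transmetalates readily and the aldehyde is untouched.

Step 2
Reactants: 3 2-(3,5-dimethoxyphenyl)-3,4,5-trimethoxybenzaldehyde
Product: 4 rac-1-[2-(3,5-dimethoxyphenyl)-3,4,5-trimethoxyphenyl]propan-1-ol
Conditions: EtMgBr, THF, 0 °C; aq NH4Cl
Reagents that add atoms: ethylmagnesium bromide, CC[Mg]Br
Why: Grignard addition to the aryl aldehyde installs C8 and C9 on C7; the carbinol centre is formed as a racemate on purpose, because C7 becomes a ketone in step 5.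

Step 3
Reactants: 4 rac-1-[2-(3,5-dimethoxyphenyl)-3,4,5-trimethoxyphenyl]propan-1-ol; 5 (3-bromopropoxy)(tert-butyl)dimethylsilane
Product: 7 rac-1-[2-[1-[3-(tert-butyldimethylsilyloxy)propyl]-3,5-dimethoxycyclohexa-2,5-dien-1-yl]-3,4,5-trimethoxyphenyl]propan-1-ol, via dilithium alkoxide-cyclohexadienide 6 (not isolated)
Conditions: n-BuLi (1.0 equiv), THF, −78 °C; Li (2.5 equiv), NH3/THF, −78 °C; then 5 (3 equiv); NH4Cl
Reagents that add atoms: none
Why: Birch reductive alkylation of a 3,5-dimethoxybiaryl, in which the carbinol is protected as its lithium alkoxide against benzylic C–O cleavage, two electrons enter ring C (C1' and C4' carry no donor), ammonia protonates C4' and the aryl-stabilised C1' carbanion 6 is alkylated by the unactivated primary bromide 5, which unlike a 3-halopropanoate ester cannot eliminate to an acrylate; C1' is not stereogenic because the two arms of ring C are identical.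

Step 4
Reactants: 7 rac-1-[2-[1-[3-(tert-butyldimethylsilyloxy)propyl]-3,5-dimethoxycyclohexa-2,5-dien-1-yl]-3,4,5-trimethoxyphenyl]propan-1-ol
Product: 8 rac-3-[1-[6-(1-hydroxypropyl)-2,3,4-trimethoxyphenyl]-3,5-dimethoxycyclohexa-2,5-dien-1-yl]propan-1-ol
Conditions: TBAF, THF, rt
Reagents that add atoms: none
Why: Fluoride cleaves the primary silyl ether under non-acidic conditions that leave the acid-labile bis-enol ether of ring C intact.

Step 5
Reactants: 8 rac-3-[1-[6-(1-hydroxypropyl)-2,3,4-trimethoxyphenyl]-3,5-dimethoxycyclohexa-2,5-dien-1-yl]propan-1-ol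
Product: 9 3-[3,5-dimethoxy-1-(2,3,4-trimethoxy-6-propanoylphenyl)cyclohexa-2,5-dien-1-yl]propanoic acid
Conditions: (n-Pr)4N[RuO4] (10 mol %), NMO·H2O (10 equiv), MeCN, rt
Reagents that add atoms: water (from NMO·H2O), O
Why: Ley–Griffith oxidation with excess NMO hydrate takes the secondary benzylic alcohol to the C7 ketone and the primary alcohol through the aldehyde hydrate to the acid in one pot under neutral conditions that spare the enol ethers; the racemic C7 centre is erased here.

Step 6
Reactants: 9 3-[3,5-dimethoxy-1-(2,3,4-trimethoxy-6-propanoylphenyl)cyclohexa-2,5-dien-1-yl]propanoic acid; 10 (S)-4-benzyl-2-oxazolidinone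
Product: 12 (S)-4-benzyl-3-[3-[3,5-dimethoxy-1-(2,3,4-trimethoxy-6-propanoylphenyl)cyclohexa-2,5-dien-1-yl]propanoyl]oxazolidin-2-one, via pivalic mixed anhydride 11 (not isolated)
Conditions: PivCl, Et3N, THF, −20 °C; then 10, LiCl, −20 °C to rt
Reagents that add atoms: none
Why: N-acylation of the oxazolidinone through the mixed pivalic anhydride with LiCl and Et3N is mild enough neither to enolise the ketone nor to hydrolyse ring C, and the stereocentre of 10 is not touched.

Step 7
Reactants: 12 (S)-4-benzyl-3-[3-[3,5-dimethoxy-1-(2,3,4-trimethoxy-6-propanoylphenyl)cyclohexa-2,5-dien-1-yl]propanoyl]oxazolidin-2-one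
Product: 14 (8S,8'R) ring B keto imide [C7 ketone; C8 methyl trans to the C8' carbonyl bound to N of (S)-4-benzyloxazolidin-2-one; ring C 3',5'-dimethoxycyclohexa-2',5'-diene], via dilithium bis-enolate 13 (not isolated)
Conditions: LiN(i-Pr)2 (2.2 equiv), THF, −78 °C; Fe(acac)3 (2.2 equiv), −78 °C to rt, 0.01 M; then DBU (0.2 equiv), rt
Reagents that add atoms: none
Why: LiN(i-Pr)2 turns both carbonyl groups into lithium enolates (13), trivalent iron in Fe(acac)3 takes one electron from one of them, the α-carbonyl radical so formed is captured by the second enolate in the same molecule, and a second equivalent of Fe(acac)3 oxidises the resulting ketyl radical anion to the 1,4-dicarbonyl compound, leaving divalent iron. The closest known reaction is the intermolecular oxidative heterocoupling of an N-acyloxazolidinone enolate with a ketone enolate by Fe(acac)3, together with intramolecular oxidative enolate couplings used to close carbocycles. Ring B closes as a seven-membered ring in a 7-exo-trig mode with respect to the imide enolate C8'=C9' (7-endo-trig with respect to the ketone enolate C7=C8), helped by the arene C1–C2 bond and the quaternary C1', which hold the two chains close. C8' is controlled by the chelated Z-enolate of the (S)-4-benzyloxazolidinone, whose benzyl group covers one face so that C8 bonds to the other (8'R, the sense seen in alkylations of this auxiliary), and C8 is controlled thermodynamically: DBU equilibrates it through the ketone enol to the 8S isomer with the C8 methyl and the C8' acyl group trans and pseudo-equatorial, while the α-branched imide centre resists deprotonation. The step needs cross-coupling over homo-coupling and ring closure over oligomerisation, secured by the tether and by high dilution, and it needs ring C to stay inert, secured by carrying it as the 3,5-dimethoxy-1,4-diene, which has no electron-poor double bond for an enolate and no hydrogen acidic enough for the amide base.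

Step 8
Reactants: 14 (8S,8'R) ring B keto imide
Product: 15 (8S,8'R) ring B diol (C7–OH as a mixture of epimers; C9'–OH; ring C diene)
Conditions: LiBH4 (4 equiv), MeOH (1 equiv), THF, 0 °C to rt
Reagents that add atoms: none
Why: LiBH4 reduces the N-acyloxazolidinone to the primary alcohol at C9' with release of auxiliary 10 and also reduces the C7 ketone; hydride should enter C7 mainly from the face away from the pseudo-axial arm of ring C, so the C7 configuration is not relied upon here and is set in step 11, while this non-basic reductant leaves C8 and C8' unchanged.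

Step 9
Reactants: 15 (8S,8'R) ring B diol (C7 epimers)
Product: 16 (8S,8'R) C9' p-toluenesulfonate of diol 15 (C7 epimers)
Conditions: TsCl (1.2 equiv), Et3N, DMAP (cat.), CH2Cl2, 0 °C
Reagents that add atoms: p-toluenesulfonyl chloride, Cc1ccc(cc1)S(=O)(=O)Cl
Why: Sulfonylation is selective for the unhindered primary hydroxyl over the secondary benzylic hydroxyl, which is flanked by the C8 methyl group and the ortho-substituted arene.

Step 10
Reactants: 16 (8S,8'R) C9' p-toluenesulfonate (C7 epimers)
Product: 17 (8S,8'R) ring B alcohol with methyl groups on C8 and C8' (C7 epimers; ring C diene)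
Conditions: LiBHEt3 (3 equiv), THF, 0 °C to rt; H2O
Reagents that add atoms: none
Why: Hydride displaces the primary sulfonate by SN2 to give the C8' methyl group, and the C7 alkoxide cannot close a tetrahydrofuran because it is trans to C9' in the 7S epimer and both groups are pseudo-equatorial in the 7R epimer.

Step 11
Reactants: 17 (8S,8'R) ring B alcohol (C7 epimers)
Product: 18 (7R,8S,8'R) ring B alcohol (ring C diene)
Conditions: Ru(CO)2Cl(η5-C5Ph5) (5 mol %), KOtBu (5 mol %), toluene, rt to 50 °C
Reagents that add atoms: none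
Why: Reversible ruthenium-catalysed dehydrogenation and rehydrogenation of the secondary alcohol (the alcohol racemisation manifold of dynamic kinetic resolutions) equilibrates C7 through the ketone, and the mixture should converge on the 7R epimer, in which the hydroxyl and both methyl groups are pseudo-equatorial and the hydroxyl avoids the syn-axial arm of ring C; any minor epimer can be separated and recycled.

Step 12
Reactants: 18 (7R,8S,8'R) ring B alcohol
Product: 19 (7R,8S,8'R) C7 tert-butyldimethylsilyl ether (ring C diene)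
Conditions: TBSOTf, 2,6-lutidine, CH2Cl2, −78 to 0 °C
Reagents that add atoms: tert-butyldimethylsilyl trifluoromethanesulfonate, CC(C)(C)[Si](C)(C)OS(=O)(=O)C(F)(F)F
Why: A silyl triflate with a hindered pyridine base silylates the hindered secondary alcohol without acid and protects it from the oxidant of step 13.

Step 13
Reactants: 19 (7R,8S,8'R) C7 silyl ether (ring C diene)
Product: 20 (7R,8S,8'R) C7 silyl ether with ring C as the 3',5'-dimethoxycyclohexa-2',5'-dien-4'-one
Conditions: Rh2(cap)4 (dirhodium tetrakis(caprolactamate), 1 mol %), t-BuOOH (5 equiv, in decane), K2CO3, CH2Cl2, rt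
Reagents that add atoms: tert-butyl hydroperoxide, CC(C)(C)OO
Why: Bis-allylic oxidation of a Birch-type 1,4-diene to the cross-conjugated dienone, in which a tert-butylperoxy radical abstracts the weak doubly allylic C4'–H, the pentadienyl radical is trapped at its central carbon C4' and the mixed peroxide collapses to the ketone; the quaternary C1' prevents aromatisation and the carbonate buffer protects the enol ethers.

Step 14
Reactants: 20 (7R,8S,8'R) silyl ether dienone
Product: 21 CNP0288561.1, the (7R,8S,8'R) spirodienone alcohol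
Conditions: HF·pyridine, pyridine, THF, 0 °C to rt
Reagents that add atoms: none
Why: Buffered fluoride cleaves the silyl ether without ionising the benzylic C7–O bond or forming an alkoxide that could add to the dienone, and no stereocentre is affected.

Compound list
1 | 2-bromo-3,4,5-trimethoxybenzaldehyde | O=Cc1cc(OC)c(OC)c(OC)c1Br | starting material
2 | 3,5-dimethoxyphenylboronic acid | COc1cc(cc(OC)c1)B(O)O | starting material
3 | 2-(3,5-dimethoxyphenyl)-3,4,5-trimethoxybenzaldehyde | O=Cc1cc(OC)c(OC)c(OC)c1-c1cc(OC)cc(OC)c1 | intermediate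
4 | rac-1-[2-(3,5-dimethoxyphenyl)-3,4,5-trimethoxyphenyl]propan-1-ol | CCC(O)c1cc(OC)c(OC)c(OC)c1-c1cc(OC)cc(OC)c1 | intermediate
5 | (3-bromopropoxy)(tert-butyl)dimethylsilane | CC(C)(C)[Si](C)(C)OCCCBr | starting material
6 | dilithium alkoxide-cyclohexadienide of 4 (C7–OLi, carbanion at C1', C4' protonated) | [Li+].[Li+].CCC([O-])c1cc(OC)c(OC)c(OC)c1[C-]1C=C(OC)CC(OC)=C1 | intermediate (not isolated)
7 | rac-1-[2-[1-[3-(tert-butyldimethylsilyloxy)propyl]-3,5-dimethoxycyclohexa-2,5-dien-1-yl]-3,4,5-trimethoxyphenyl]propan-1-ol | CCC(O)c1cc(OC)c(OC)c(OC)c1C1(CCCO[Si](C)(C)C(C)(C)C)C=C(OC)CC(OC)=C1 | intermediate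
8 | rac-3-[1-[6-(1-hydroxypropyl)-2,3,4-trimethoxyphenyl]-3,5-dimethoxycyclohexa-2,5-dien-1-yl]propan-1-ol | CCC(O)c1cc(OC)c(OC)c(OC)c1C1(CCCO)C=C(OC)CC(OC)=C1 | intermediate
9 | 3-[3,5-dimethoxy-1-(2,3,4-trimethoxy-6-propanoylphenyl)cyclohexa-2,5-dien-1-yl]propanoic acid | CCC(=O)c1cc(OC)c(OC)c(OC)c1C1(CCC(=O)O)C=C(OC)CC(OC)=C1 | intermediate
10 | (S)-4-benzyl-2-oxazolidinone | O=C1N[C@@H](Cc2ccccc2)CO1 | starting material
11 | pivalic mixed anhydride of acid 9 | CCC(=O)c1cc(OC)c(OC)c(OC)c1C1(CCC(=O)OC(=O)C(C)(C)C)C=C(OC)CC(OC)=C1 | intermediate (not isolated)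
12 | (S)-4-benzyl-3-[3-[3,5-dimethoxy-1-(2,3,4-trimethoxy-6-propanoylphenyl)cyclohexa-2,5-dien-1-yl]propanoyl]oxazolidin-2-one | COC1=CC(C=C(OC)C1)(CCC(=O)N1[C@@H](Cc2ccccc2)COC1=O)c1c(OC)c(OC)c(OC)cc1C(=O)CC | intermediate
13 | dilithium bis-enolate of 12 (Z-enolates at C7=C8 and C9'=C8') | [Li+].[Li+].C/C=C(\[O-])c1cc(OC)c(OC)c(OC)c1C1(C/C=C(\[O-])N2[C@@H](Cc3ccccc3)COC2=O)C=C(OC)CC(OC)=C1 | intermediate (not isolated)
14 | (4S)-4-benzyl-3-[[(7R,8S)-2,3,3',4,5'-pentamethoxy-8-methyl-9-oxo-6,7,8,9-tetrahydrospiro[benzo[7]annulene-5,1'-cyclohexa[2,5]dien]-7-yl]carbonyl]oxazolidin-2-one; lignan labels (8S,8'R) | COC1=CC2(C=C(OC)C1)C[C@@H](C(=O)N1[C@@H](Cc3ccccc3)COC1=O)[C@H](C)C(=O)c1cc(OC)c(OC)c(OC)c12 | intermediate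
15 | (7R,8S)-7-(hydroxymethyl)-2,3,3',4,5'-pentamethoxy-8-methyl-6,7,8,9-tetrahydrospiro[benzo[7]annulene-5,1'-cyclohexa[2,5]dien]-9-ol, epimers at the carbinol carbon (lignan C7) | COC1=CC2(C=C(OC)C1)C[C@@H](CO)[C@H](C)C(O)c1cc(OC)c(OC)c(OC)c12 | intermediate
16 | [(7R,8S)-9-hydroxy-2,3,3',4,5'-pentamethoxy-8-methyl-6,7,8,9-tetrahydrospiro[benzo[7]annulene-5,1'-cyclohexa[2,5]dien]-7-yl]methyl 4-methylbenzenesulfonate, epimers at lignan C7 | COC1=CC2(C=C(OC)C1)C[C@@H](COS(=O)(=O)c3ccc(C)cc3)[C@H](C)C(O)c1cc(OC)c(OC)c(OC)c12 | intermediate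
17 | (7R,8S)-2,3,3',4,5'-pentamethoxy-7,8-dimethyl-6,7,8,9-tetrahydrospiro[benzo[7]annulene-5,1'-cyclohexa[2,5]dien]-9-ol, epimers at lignan C7 | COC1=CC2(C=C(OC)C1)C[C@@H](C)[C@H](C)C(O)c1cc(OC)c(OC)c(OC)c12 | intermediate
18 | (7R,8S,9R)-2,3,3',4,5'-pentamethoxy-7,8-dimethyl-6,7,8,9-tetrahydrospiro[benzo[7]annulene-5,1'-cyclohexa[2,5]dien]-9-ol; lignan labels (7R,8S,8'R) | COC1=CC2(C=C(OC)C1)C[C@@H](C)[C@H](C)[C@@H](O)c1cc(OC)c(OC)c(OC)c12 | intermediate
19 | tert-butyldimethylsilyl ether of 18 at the carbinol oxygen | COC1=CC2(C=C(OC)C1)C[C@@H](C)[C@H](C)[C@@H](O[Si](C)(C)C(C)(C)C)c1cc(OC)c(OC)c(OC)c12 | intermediate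
20 | (7R,8S,9R)-9-(tert-butyldimethylsilyloxy)-2,3,3',4,5'-pentamethoxy-7,8-dimethyl-6,7,8,9-tetrahydrospiro[benzo[7]annulene-5,1'-cyclohexa[2,5]dien]-4'-one | COC1=CC2(C=C(OC)C1=O)C[C@@H](C)[C@H](C)[C@@H](O[Si](C)(C)C(C)(C)C)c1cc(OC)c(OC)c(OC)c12 | intermediate
21 | CNP0288561.1, (7R,8S,9R)-9-hydroxy-2,3,3',4,5'-pentamethoxy-7,8-dimethyl-6,7,8,9-tetrahydrospiro[benzo[7]annulene-5,1'-cyclohexa[2,5]dien]-4'-one; lignan labels (7R,8S,8'R) | COC1=CC2(C=C(OC)C1=O)C[C@@H](C)[C@H](C)[C@@H](O)c1cc(OC)c(OC)c(OC)c12 | target

Total step count: 14 steps.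
Longest linear sequence: 14 steps, from 1 to 21; 2, 5 and 10 are bought.

Steps most likely to fail

1. Step 7. The two enolate carbons may not find each other: the seven-membered closure may be slower than intermolecular homo-coupling, the electrophilic α-keto radical at C8 may instead add to an electron-rich enol ether double bond of ring C, and facial control at C8' may erode if the imide enolate is the partner that is oxidised. The fallback closes the same bond by a polar, two-electron route and sets out from keto acid 9. The carboxylate and ketone enolate dianion (LiN(SiMe3)2, 2.1 equiv, THF, −78 °C; only the ketone is enolised) is brominated with N-bromosuccinimide at −78 °C, where the lithium enolate outruns the enol ethers, to give the α-bromo keto acid F1. Activation with PivCl and Et3N gives the pivalic mixed anhydride F2, which acylates lithiated 10 at −78 °C to give the α-bromo keto imide F3. NaN(SiMe3)2 (THF, −78 to −40 °C) then forms the chelated sodium Z-enolate of the imide, which displaces bromide at C8 in an intramolecular oxazolidinone enolate alkylation from the face opposite the benzyl group. DBU equilibration of C8 brings the route back to 14.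

2. Step 13. Hydrogen abstraction at C4' may be followed by oxygen capture at C2' or C6' (transposed, conjugated products), peroxy radicals may attack the enol ether double bonds, or the C7–H next to the silyl ether may be abstracted. The fallback replaces radical C–H oxidation by metalation and oxygenation and sets out from 19. t-BuLi (THF, −78 °C) removes a proton from C4', the CH2 flanked by the two methoxy-bearing sp2 carbons and the known metalation site of 1,5-dimethoxycyclohexa-1,4-dienes, to give the C4' dienyllithium F4. Oxidation in the same flask with 2-(phenylsulfonyl)-3-phenyloxaziridine gives the C4' alcohol F5 (both orientations of the hydroxyl, of no consequence). MnO2 in CH2Cl2 oxidises this doubly allylic alcohol to dienone 20, where the route is rejoined.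

3. Step 3. Electron transfer into the twisted, doubly ortho-substituted biaryl may stop short, and the hindered C1' carbanion may be protonated by ammonia faster than the unactivated bromide alkylates it, which would leave the C1'–H diene. The fallback builds the side chain in two stages and sets out from 4. The same reduction is run, but carbanion 6 is captured with allyl bromide, the most reactive class of electrophile for such carbanions, to give the allyl diene F6. Hydroboration of the terminal alkene with 9-borabicyclo[3.3.1]nonane (2.2 equiv; the secondary hydroxyl is tied up as its borinate, and the trisubstituted enol ethers react far more slowly with this borane) gives the bis(9-borabicyclononyl) adduct F7. Alkaline H2O2 work-up gives diol 8, where the route is rejoined.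

Further compounds
F1 | step 7 | rac-3-[1-[6-(2-bromopropanoyl)-2,3,4-trimethoxyphenyl]-3,5-dimethoxycyclohexa-2,5-dien-1-yl]propanoic acid | CC(Br)C(=O)c1cc(OC)c(OC)c(OC)c1C1(CCC(=O)O)C=C(OC)CC(OC)=C1
F2 | step 7 | pivalic mixed anhydride of F1 | CC(Br)C(=O)c1cc(OC)c(OC)c(OC)c1C1(CCC(=O)OC(=O)C(C)(C)C)C=C(OC)CC(OC)=C1
F3 | step 7 | (S)-4-benzyl-3-[3-[1-[6-(2-bromopropanoyl)-2,3,4-trimethoxyphenyl]-3,5-dimethoxycyclohexa-2,5-dien-1-yl]propanoyl]oxazolidin-2-one (epimers at the C–Br carbon) | COC1=CC(C=C(OC)C1)(CCC(=O)N1[C@@H](Cc2ccccc2)COC1=O)c1c(OC)c(OC)c(OC)cc1C(=O)C(C)Br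
F4 | step 13 | C4' dienyllithium derived from 19 | [Li+].COC1=CC2(C=C(OC)[CH-]1)C[C@@H](C)[C@H](C)[C@@H](O[Si](C)(C)C(C)(C)C)c1cc(OC)c(OC)c(OC)c12
F5 | step 13 | C4' alcohol derived from 19 (both orientations at C4') | COC1=CC2(C=C(OC)C1O)C[C@@H](C)[C@H](C)[C@@H](O[Si](C)(C)C(C)(C)C)c1cc(OC)c(OC)c(OC)c12
F6 | step 3 | rac-1-[2-(1-allyl-3,5-dimethoxycyclohexa-2,5-dien-1-yl)-3,4,5-trimethoxyphenyl]propan-1-ol | CCC(O)c1cc(OC)c(OC)c(OC)c1C1(CC=C)C=C(OC)CC(OC)=C1
F7 | step 3 | bis(9-borabicyclo[3.3.1]nonan-9-yl) adduct of F6 (O-borinate at C7, B-alkyl at the chain end) | CCC(OB1C2CCCC1CCC2)c1cc(OC)c(OC)c(OC)c1C1(CCCB2C3CCCC2CCC3)C=C(OC)CC(OC)=C1
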